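**Plan**
- Retrosynthetic cuts: first the S–O bond of the 7-sulfate, then C2'–C3' and C1'–C6' of ring B, which splits ring B into the two alkyne carbons of a 2-ethynylchromone and the four carbons of 3-methoxyfuran. The terminal alkyne carbon is then removed (back to a 2-carbaldehyde), and last C2–C3 and O1–C2 of the pyrone ring.
- Enabling feature: ring B (C1'–C6') carries a free 3'-hydroxyl beside the 4'-methoxy group, which are the ring oxygen and the methoxy group of 3-methoxyfuran. The 5-hydroxyl/C4 carbonyl pair gives a chelation site through which a Lewis acid can activate the alkyne.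
- Forward order: ring A is bought as phloroacetophenone, the pyrone ring (ring C) is closed by Claisen condensation and cyclodehydration, the aldehyde is homologated to the alkyne, and ring B is built last by cycloaddition and aromatization. A benzyl/acetyl exchange then leaves O7 as the only site for sulfation.
- Stereochemistry: the target has no stereocentre. The two bridgehead centres of the oxanorbornadiene form as a racemate and vanish in the same step, so only regiochemistry has to be controlled.

Key step: step 4

Assumption 1: aryl sulfate monoesters are drawn as hydrogen sulfates like the target; in the flask they are pyridinium or ammonium salts, which carry no separate numbers, and the free acid, prone to acid-catalysed loss of the sulfate group, is released only at the end on a cold acidic resin and kept cold.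
Assumption 2: 3-methoxyfuran (8) is taken as purchasable from specialty suppliers and is used freshly distilled.

**Step 1**
Reactants: 1 2,4,6-trihydroxyacetophenone
Product: 2 1-[4-(benzyloxy)-2,6-dihydroxyphenyl]ethan-1-one
Conditions: BnBr (1.0 equiv), K2CO3 (1.0 equiv), DMF, 0 °C → rt
Reagents that add atoms: benzyl bromide, BrCc1ccccc1
Why: Williamson etherification: the 4-hydroxyl, para to the acetyl group and the only one not locked in a hydrogen bond to the carbonyl, is the most acidic and most accessible phenol, so one equivalent of base and benzyl bromide should alkylate it in preference to the two chelated ortho hydroxyls.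

**Step 2**
Reactants: 2 1-[4-(benzyloxy)-2,6-dihydroxyphenyl]ethan-1-one; 3 ethyl 2,2-diethoxyacetate
Product: 6 7-(benzyloxy)-5-hydroxy-4-oxo-4H-chromene-2-carbaldehyde, via beta-diketone 4 (not isolated), via diethyl acetal 5 (not isolated)
Conditions: NaH (5 equiv), 3 (1.5 equiv), THF, 0 °C → reflux; then 2 M aq HCl, THF, 60 °C
Reagents that add atoms: water, O
Why: Crossed Claisen condensation of the acetophenone polyanion with the poorly enolizable alpha,alpha-dialkoxy ester gives the 1,3-diketone, and dilute aqueous acid then closes ring C by the classical cyclodehydration of an ortho-hydroxyaryl 1,3-diketone and hydrolyses the acetal, the acid being kept mild enough that the aryl benzyl ether should survive.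

**Step 3**
Reactants: 6 7-(benzyloxy)-5-hydroxy-4-oxo-4H-chromene-2-carbaldehyde
Product: 7 7-(benzyloxy)-2-ethynyl-5-hydroxy-4H-chromen-4-one
Conditions: dimethyl (1-diazo-2-oxopropyl)phosphonate (1.3 equiv), K2CO3 (3 equiv), MeOH–THF, 0 °C → rt
Reagents that add atoms: dimethyl (1-diazo-2-oxopropyl)phosphonate, COP(=O)(OC)C(=[N+]=[N-])C(C)=O
Why: Seyferth–Gilbert homologation in its Ohira–Bestmann form: methoxide cleaves the acetyl group of the reagent, the resulting diazomethylphosphonate anion olefinates the very electrophilic aldehyde, and loss of N2 with 1,2-hydrogen shift gives the terminal alkyne, while the 5-hydroxyl, partly ionized under these conditions, damps the electrophilicity of the pyrone ring toward methoxide.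

**Step 4**
Reactants: 7 7-(benzyloxy)-2-ethynyl-5-hydroxy-4H-chromen-4-one; 8 3-methoxyfuran
Product: 10 7-(benzyloxy)-5-hydroxy-2-(3-hydroxy-4-methoxyphenyl)-4H-chromen-4-one, via oxanorbornadiene 9 (not isolated)
Conditions: 8 (4 equiv), ZnI2 (0.3 equiv), CH2Cl2, 0 °C → rt; then TFA (2 equiv), 0 °C
Reagents that add atoms: none
Why: Proposed new method: ZnI2 bound at the 5-hydroxyl/C4 carbonyl chelate site polarizes the pyrone so that the terminal alkyne carbon, the vinylogous delta position of the chromone enone, becomes electrophilic enough for the very electron-rich 3-methoxyfuran to add across the triple bond in an intermolecular, asynchronous [4+2] cycloaddition that closes ring B as a six-membered carbocycle by forming C2'–C3' and C1'–C6'. The closest known reaction type is the Diels–Alder addition of furans, 3-alkoxyfurans included, to ynones and alkynoates followed by acid-induced opening of the 7-oxanorbornadiene to a phenol, and the new element is a dienophile activated only through the chromone. The selectivity needed is regiochemical: the largest HOMO coefficient of the diene sits on furan C2, which is alpha to the ring oxygen and beta to the methoxy-bearing enol ether carbon, and the largest LUMO coefficient of the dienophile sits on the terminal alkyne carbon, so these two atoms should join and place the oxygen bridge on C3' beside the methoxy carbon C4'. TFA then ionizes the C6'–O bond, because that cation is delocalized onto the methoxy-bearing C4' whereas ionization at C3' would put charge on the chromone-bearing C1', and loss of the C3' proton aromatizes ring B with the former furan oxygen as the 3'-hydroxyl. The two bridgehead stereocentres of 9 form as a racemate, are tied to each other by the bicycle and are erased on aromatization, so no stereocontrol is required. Aromatization is irreversible and so drains the retro-Diels–Alder equilibrium that usually limits furan cycloadditions.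

**Step 5**
Reactants: 10 7-(benzyloxy)-5-hydroxy-2-(3-hydroxy-4-methoxyphenyl)-4H-chromen-4-one
Product: 11 2-[3-(acetyloxy)-4-methoxyphenyl]-7-(benzyloxy)-4-oxo-4H-chromen-5-yl acetate
Conditions: Ac2O (4 equiv), pyridine, DMAP (0.1 equiv), rt
Reagents that add atoms: acetic anhydride, CC(=O)OC(C)=O
Why: DMAP-catalysed acylation with excess anhydride esterifies both the 3'-phenol and the hydrogen-bonded 5-phenol, so that after debenzylation O7 is the only free hydroxyl.

**Step 6**
Reactants: 11 2-[3-(acetyloxy)-4-methoxyphenyl]-7-(benzyloxy)-4-oxo-4H-chromen-5-yl acetate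
Product: 12 2-[3-(acetyloxy)-4-methoxyphenyl]-7-hydroxy-4-oxo-4H-chromen-5-yl acetate
Conditions: H2 (1 atm), 10% Pd/C, EtOAc–THF, rt
Reagents that add atoms: none
Why: Catalytic hydrogenolysis cleaves the benzylic C–O bond of the aryl benzyl ether at atmospheric pressure, conditions under which aryl acetates and the conjugated C2–C3 double bond of a flavone are normally left alone.

**Step 7**
Reactants: 12 2-[3-(acetyloxy)-4-methoxyphenyl]-7-hydroxy-4-oxo-4H-chromen-5-yl acetate
Product: 14 5-hydroxy-2-(3-hydroxy-4-methoxyphenyl)-4-oxo-4H-chromen-7-yl hydrogen sulfate (luteolin 4'-methyl ether 7-sulfate), via sulfated diacetate 13 (not isolated)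
Conditions: SO3·pyridine (5 equiv), pyridine, 40 °C; evaporate; 7 M NH3 in MeOH, 0 °C → rt; strongly acidic cation-exchange resin (H+ form), H2O–MeOH, 0 °C; freeze-dry
Reagents that add atoms: sulfur trioxide pyridine complex, O=S(=O)([O-])[n+]1ccccc1
Why: O-Sulfation of a phenol with the SO3·pyridine complex can only occur at the single free 7-hydroxyl, ammonolysis then removes the two aryl acetates without touching the base-stable aryl sulfate monoester anion, and cation exchange in the cold converts the ammonium salt into the hydrogen sulfate.

**Compound list**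
1 | 2,4,6-trihydroxyacetophenone | CC(=O)c1c(O)cc(O)cc1O | starting material
2 | 1-[4-(benzyloxy)-2,6-dihydroxyphenyl]ethan-1-one | CC(=O)c1c(O)cc(OCc2ccccc2)cc1O | intermediate
3 | ethyl 2,2-diethoxyacetate | CCOC(OCC)C(=O)OCC | starting material
4 | 1-[4-(benzyloxy)-2,6-dihydroxyphenyl]-4,4-diethoxybutane-1,3-dione | CCOC(OCC)C(=O)CC(=O)c1c(O)cc(OCc2ccccc2)cc1O | intermediate (not isolated)
5 | 7-(benzyloxy)-2-(diethoxymethyl)-5-hydroxy-4H-chromen-4-one | CCOC(OCC)c1cc(=O)c2c(O)cc(OCc3ccccc3)cc2o1 | intermediate (not isolated)
6 | 7-(benzyloxy)-5-hydroxy-4-oxo-4H-chromene-2-carbaldehyde | O=Cc1cc(=O)c2c(O)cc(OCc3ccccc3)cc2o1 | intermediate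
7 | 7-(benzyloxy)-2-ethynyl-5-hydroxy-4H-chromen-4-one | C#Cc1cc(=O)c2c(O)cc(OCc3ccccc3)cc2o1 | intermediate
8 | 3-methoxyfuran | COc1ccoc1 | starting material
9 | 7-(benzyloxy)-5-hydroxy-2-(5-methoxy-7-oxabicyclo[2.2.1]hepta-2,5-dien-2-yl)-4H-chromen-4-one (racemic, one enantiomer drawn) | COC1=C[C@H]2O[C@@H]1C=C2c1cc(=O)c2c(O)cc(OCc3ccccc3)cc2o1 | intermediate (not isolated)
10 | 7-(benzyloxy)-5-hydroxy-2-(3-hydroxy-4-methoxyphenyl)-4H-chromen-4-one | COc1ccc(-c2cc(=O)c3c(O)cc(OCc4ccccc4)cc3o2)cc1O | intermediate
11 | 2-[3-(acetyloxy)-4-methoxyphenyl]-7-(benzyloxy)-4-oxo-4H-chromen-5-yl acetate | COc1ccc(-c2cc(=O)c3c(OC(C)=O)cc(OCc4ccccc4)cc3o2)cc1OC(C)=O | intermediate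
12 | 2-[3-(acetyloxy)-4-methoxyphenyl]-7-hydroxy-4-oxo-4H-chromen-5-yl acetate | COc1ccc(-c2cc(=O)c3c(OC(C)=O)cc(O)cc3o2)cc1OC(C)=O | intermediate
13 | 2-[3-(acetyloxy)-4-methoxyphenyl]-4-oxo-7-(sulfooxy)-4H-chromen-5-yl acetate | COc1ccc(-c2cc(=O)c3c(OC(C)=O)cc(OS(=O)(=O)O)cc3o2)cc1OC(C)=O | intermediate (not isolated)
14 | 5-hydroxy-2-(3-hydroxy-4-methoxyphenyl)-4-oxo-4H-chromen-7-yl hydrogen sulfate (luteolin 4'-methyl ether 7-sulfate) | COc1ccc(-c2cc(=O)c3c(O)cc(OS(=O)(=O)O)cc3o2)cc1O | target

**Totals**
Total step count: 7. Longest linear sequence: 7 steps (1 → 14); compounds 3 and 8 are bought.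

**Steps most likely to fail, with fallbacks**

Step 4 (carries the new-method label). Two processes could defeat it. The alkyne, activated only through the chromone, may react more slowly than the acid-sensitive furan decomposes. Alternatively, a stepwise addition may end by proton loss from the furan, giving conjugate alkenylation of the furan instead of ring closure. The fallback uses known flavone chemistry, sets out from 2 and returns at 10, with ring B brought in ready-made. Claisen–Schmidt condensation of 2 with isovanillin (3-hydroxy-4-methoxybenzaldehyde; KOH, EtOH–H2O, rt) should give the chalcone (E)-1-[4-(benzyloxy)-2,6-dihydroxyphenyl]-3-(3-hydroxy-4-methoxyphenyl)prop-2-en-1-one F1. Oxidative cyclization of F1 with I2 (0.1 equiv) in DMSO at 120 °C should then close the pyrone ring and deliver 10.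

Step 3. Methoxide may add in conjugate fashion to the newly formed ynenone or open the pyrone ring, and the diazophosphonate anion may undergo dipolar cycloaddition to the enone instead of olefinating the aldehyde. The fallback sets out from 2, bypasses 6 and returns at 7, bringing the alkyne in with the acyl partner instead of making it by homologation. Acylation of the trianion of 2 (LiN(SiMe3)2, THF, −78 °C) with ethyl 3-(trimethylsilyl)propiolate should give 1-[4-(benzyloxy)-2,6-dihydroxyphenyl]-5-(trimethylsilyl)pent-4-yne-1,3-dione F2. Acid cyclodehydration (TsOH·H2O, toluene, 60 °C) should give 7-(benzyloxy)-5-hydroxy-2-[(trimethylsilyl)ethynyl]-4H-chromen-4-one F3. Desilylation with Bu4NF buffered with AcOH (THF, 0 °C) should then give 7 without exposure to methoxide.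

Step 2. C-acylation of the poorly soluble polysodium salt may stall, and the hot aqueous acid needed for acetal hydrolysis may erode the benzyl ether or degrade the aldehyde. The fallback sets out from 2 and returns at 6, reaching the aldehyde through the ester oxidation level. Claisen condensation with diethyl oxalate (NaOEt, EtOH, reflux) should give the diketo ester ethyl 4-[4-(benzyloxy)-2,6-dihydroxyphenyl]-2,4-dioxobutanoate F4. Ring closure in ethanolic HCl should give ethyl 7-(benzyloxy)-5-hydroxy-4-oxo-4H-chromene-2-carboxylate F5. NaBH4 reduction (MeOH–THF, 0 °C) should give 7-(benzyloxy)-5-hydroxy-2-(hydroxymethyl)-4H-chromen-4-one F6, and oxidation with activated MnO2 (CH2Cl2, rt) should give 6.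

**Further compounds**
F1 | step 4 | (E)-1-[4-(benzyloxy)-2,6-dihydroxyphenyl]-3-(3-hydroxy-4-methoxyphenyl)prop-2-en-1-one | COc1ccc(/C=C/C(=O)c2c(O)cc(OCc3ccccc3)cc2O)cc1O
F2 | step 3 | 1-[4-(benzyloxy)-2,6-dihydroxyphenyl]-5-(trimethylsilyl)pent-4-yne-1,3-dione | C[Si](C)(C)C#CC(=O)CC(=O)c1c(O)cc(OCc2ccccc2)cc1O
F3 | step 3 | 7-(benzyloxy)-5-hydroxy-2-[(trimethylsilyl)ethynyl]-4H-chromen-4-one | C[Si](C)(C)C#Cc1cc(=O)c2c(O)cc(OCc3ccccc3)cc2o1
F4 | step 2 | ethyl 4-[4-(benzyloxy)-2,6-dihydroxyphenyl]-2,4-dioxobutanoate | CCOC(=O)C(=O)CC(=O)c1c(O)cc(OCc2ccccc2)cc1O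
F5 | step 2 | ethyl 7-(benzyloxy)-5-hydroxy-4-oxo-4H-chromene-2-carboxylate | CCOC(=O)c1cc(=O)c2c(O)cc(OCc3ccccc3)cc2o1
F6 | step 2 | 7-(benzyloxy)-5-hydroxy-2-(hydroxymethyl)-4H-chromen-4-one | OCc1cc(=O)c2c(O)cc(OCc3ccccc3)cc2o1
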